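The route disconnects the C2–C3 bond of the inner dihydrobenzofuran. C3 is a diarylmethine held between ring-A carbon a2 and ring-D carbon d1, and it sits next to the ether carbon C2 on the a3 oxygen. C3 can therefore be a diaryl carbene and C2 the CH2 of a 4-methoxybenzyl ether. One operation closes the five-membered ring, forms C2–C3 and sets C3 (by the catalyst) and C2 (by equilibration). The precursor is a 5-diazo-dibenzosuberane carrying the ArCH centre C8, a single 4-methoxybenzyl ether on a3, and a bromine on a6 that later anchors the second, analogous ring closure.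

Key step: step 11

**Labels.** Ring A (central ring): a1 bears C7H2, a2 bears C3, a3 bears the inner furan oxygen, a4 is CH, a5 bears the outer furan oxygen, a6 bears C3′. Ring D (fused dimethoxy ring): d1 bears C3, d3 and d5 bear oxygen, d6 bears C8. The seven-membered ring is C8–C7–a1–a2–C3–d1–d6. C2/C3 and C2′/C3′ are the sp3 carbons of the inner and outer dihydrobenzofuran; ring E is the pendant 3,5-dioxygenated ring on C3′. In dibenzo[a,d][7]annulene numbering of the tricyclic ketones, C5 = future C3, C10 = C8, C11 = C7, C1 = a6, C2 = a5, C4 = a3.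

**Stereochemistry of the target.** 8S, 2S, 3S, 2′R, 3′R. Both dihydrobenzofurans are 2,3-trans and of opposite absolute sense.

**Catalysts.** The iridium ligand is used as the enantiomer that delivers 8S, and Rh2(PTAD)4 as the one that delivers 3S in step 11 and the one that delivers 3′R in step 16. A first run of each step shows which enantiomer that is.

**Design points.**
- Only one 4-methoxybenzyl (PMB) ether is present at a time. Such an ether would not survive the acid that equilibrates C2 or any Lewis acid, so the a5 oxygen stays a methyl ether until it is freed by chelation-controlled demethylation next to the second ketone.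
- Carbon a6 is marked with bromine before the seven-membered ring is closed. After the first ring closure, carbon d2 of ring D is as activated as a6, so a late intermolecular Friedel–Crafts aroylation could not be trusted to find a6.
- Ring A goes through the Friedel–Crafts closure as methyl ethers; each PMB ether is introduced afterwards.

Step 1
Reactants: 1 methyl 3,5-dimethoxybenzoate
Product: 2 methyl 2-bromo-3,5-dimethoxybenzoate
Conditions: NBS, MeCN, 0 °C → rt
Reagents that add atoms: N-bromosuccinimide, O=C1CCC(=O)N1Br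
Why: Electrophilic aromatic bromination should go to C2, which is para to one methoxy group and ortho to the other, rather than to C4, which is flanked by both methoxy groups.

Step 2
Reactants: 3 1-ethynyl-4-methoxybenzene
Product: 4 2,2′-[(E)-1-(4-methoxyphenyl)ethene-1,2-diyl]bis(4,4,5,5-tetramethyl-1,3,2-dioxaborolane) (boron atoms cis)
Conditions: B2pin2, Pt(PPh3)4 (3 mol %), DMF, 80 °C
Reagents that add atoms: bis(pinacolato)diboron, CC1(C)OB(OC1(C)C)B1OC(C)(C)C(C)(C)O1
Why: Alkyne diboration catalysed by zerovalent platinum adds both boron atoms to the same face, which fixes the alkene geometry that the next two couplings keep.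

Step 3
Reactants: 4 2,2′-[(E)-1-(4-methoxyphenyl)ethene-1,2-diyl]bis(4,4,5,5-tetramethyl-1,3,2-dioxaborolane), 5 1-iodo-3,5-dimethoxybenzene
Product: 6 2-[(E)-2-(3,5-dimethoxyphenyl)-1-(4-methoxyphenyl)ethenyl]-4,4,5,5-tetramethyl-1,3,2-dioxaborolane
Conditions: PdCl2(dppf) (3 mol %), K2CO3, dioxane/H2O, rt
Reagents that add atoms: none
Why: In this Suzuki–Miyaura coupling the unhindered terminal C–B bond of a 1,2-diborylalkene transmetalates faster than the internal α-aryl C–B bond, so one equivalent of aryl iodide should arylate C7 alone with retention of geometry.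

Step 4
Reactants: 6 2-[(E)-2-(3,5-dimethoxyphenyl)-1-(4-methoxyphenyl)ethenyl]-4,4,5,5-tetramethyl-1,3,2-dioxaborolane, 2 methyl 2-bromo-3,5-dimethoxybenzoate
Product: 8 (Z)-2-[2-(3,5-dimethoxyphenyl)-1-(4-methoxyphenyl)ethenyl]-3,5-dimethoxybenzoic acid, via methyl ester 7 (not isolated)
Conditions: Pd(OAc)2 (5 mol %), SPhos, K3PO4, toluene/H2O, 90 °C; then NaOH, MeOH/H2O, 70 °C; HCl
Reagents that add atoms: sodium hydroxide, [Na+].[OH-]
Why: A Suzuki–Miyaura coupling with the bulky electron-rich SPhos ligand should join the di-ortho-substituted bromide to the alkenyl boronate with retention (ring D cis to ring A), and saponification in the same pot frees the acid that directs the next step.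

Step 5
Reactants: 8 (Z)-2-[2-(3,5-dimethoxyphenyl)-1-(4-methoxyphenyl)ethenyl]-3,5-dimethoxybenzoic acid
Product: 9 2-[(1S)-2-(3,5-dimethoxyphenyl)-1-(4-methoxyphenyl)ethyl]-3,5-dimethoxybenzoic acid
Conditions: H2 (6 atm), [Ir(cod)(SIPHOX)]B[3,5-(CF3)2C6H3]4 (1 mol %, ligand of like axial and central configuration, enantiomer giving 8S), Cs2CO3 (0.5 equiv), MeOH, 45 °C; HCl work-up
Reagents that add atoms: none
Why: In this carboxylate-directed iridium-catalysed asymmetric hydrogenation the ring-D carboxylate binds iridium and holds the single alkene isomer in the chiral P,N pocket, so hydrogen should add to one face of C8 and set 8S.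

Step 6
Reactants: 9 2-[(1S)-2-(3,5-dimethoxyphenyl)-1-(4-methoxyphenyl)ethyl]-3,5-dimethoxybenzoic acid
Product: 10 2-[(1S)-2-(2-bromo-3,5-dimethoxyphenyl)-1-(4-methoxyphenyl)ethyl]-3,5-dimethoxybenzoic acid
Conditions: NBS (1.0 equiv), CH2Cl2, −40 → 0 °C, dark
Reagents that add atoms: N-bromosuccinimide, O=C1CCC(=O)N1Br
Why: Electrophilic bromination should pick ring A, the only dimethoxyarene without an electron-withdrawing group, at one of its two equivalent carbons ortho to the CH2 group and para to a methoxy group, which marks a6.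

Step 7
Reactants: 10 2-[(1S)-2-(2-bromo-3,5-dimethoxyphenyl)-1-(4-methoxyphenyl)ethyl]-3,5-dimethoxybenzoic acid
Product: 12 (10S)-1-bromo-2,4,7,9-tetramethoxy-10-(4-methoxyphenyl)-10,11-dihydro-5H-dibenzo[a,d][7]annulen-5-one, via mixed anhydride 11 (not isolated)
Conditions: (CF3CO)2O, CH2Cl2, 0 °C → rt
Reagents that add atoms: none
Why: Intramolecular Friedel–Crafts acylation through the mixed trifluoroacetic anhydride should close the seven-membered ring at a2, the only free ring-A carbon in reach and ortho/para to two methoxy groups, whereas the six-membered alternative would attack the anisyl ring meta to its methoxy group.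

Step 8
Reactants: 12 (10S)-1-bromo-2,4,7,9-tetramethoxy-10-(4-methoxyphenyl)-10,11-dihydro-5H-dibenzo[a,d][7]annulen-5-one
Product: 13 (10S)-1-bromo-4-hydroxy-2,7,9-trimethoxy-10-(4-methoxyphenyl)-10,11-dihydro-5H-dibenzo[a,d][7]annulen-5-one
Conditions: BCl3 (1.5 equiv), CH2Cl2, −78 → 0 °C; H2O
Reagents that add atoms: none
Why: Chelation-controlled ether cleavage should remove only the methyl group on a3, because BCl3 bound to the ketone oxygen reaches only the ortho methoxy group and the other methyl ethers are meta, para or remote.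

Step 9
Reactants: 13 (10S)-1-bromo-4-hydroxy-2,7,9-trimethoxy-10-(4-methoxyphenyl)-10,11-dihydro-5H-dibenzo[a,d][7]annulen-5-one, 14 4-methoxybenzyl chloride
Product: 15 (10S)-1-bromo-2,7,9-trimethoxy-4-[(4-methoxybenzyl)oxy]-10-(4-methoxyphenyl)-10,11-dihydro-5H-dibenzo[a,d][7]annulen-5-one
Conditions: K2CO3, n-Bu4NI (cat.), DMF, 60 °C
Reagents that add atoms: none
Why: Williamson ether synthesis on the chelated phenol with iodide catalysis should install the ether whose CH2 becomes C2, under a base too weak to touch the C8 hydrogen.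

Step 10
Reactants: 15 (10S)-1-bromo-2,7,9-trimethoxy-4-[(4-methoxybenzyl)oxy]-10-(4-methoxyphenyl)-10,11-dihydro-5H-dibenzo[a,d][7]annulen-5-one
Product: 16 hydrazone of 15 at C5 (C=N–NH2; geometry at C=N immaterial)
Conditions: N2H4·H2O (excess), AcOH (cat.), n-BuOH, 110 °C
Reagents that add atoms: hydrazine, NN
Why: Acid-catalysed condensation of the diaryl ketone with a large excess of hydrazine should give the N-unsubstituted hydrazone and suppress azine formation, as is usual for dibenzosuberones.

Step 11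
Reactants: 16 hydrazone of 15 at C5
Product: 19 (2S,3S,8S)-a6-bromo-a5,d3,d5-trimethoxy-2,8-bis(4-methoxyphenyl) inner tetracycle (trans-2,3-dihydrobenzofuran on a2/a3 of the dibenzosuberane), via diazo compound 17 (not isolated), via cis isomer 18 (not isolated)
Conditions: MnO2 (10 equiv), CH2Cl2, rt, dark; Rh2(PTAD)4 (1 mol %, enantiomer giving 3S), 0 °C; filter (Celite); TFA, CH2Cl2, 0 °C → rt
Reagents that add atoms: none
Why: MnO2 dehydrogenates the hydrazone to diazo compound 17, which loses N2 on Rh2(PTAD)4 to give an electrophilic divalent rhodium carbene at C3 that lacks any β-hydrogen and so cannot escape by a 1,2-shift; it takes a hydrogen from the OCH2 group on a3, activated by the ether oxygen and the 4-methoxyphenyl ring, and C–C bond formation is concerted with or immediately follows that transfer. The closest known reaction is the enantioselective intramolecular C–H insertion of hydrazone-derived donor/donor carbenes into benzylic ether C–H bonds to give 2,3-diaryl-2,3-dihydrobenzofurans, applied here to a carbene held in a seven-membered ring. The furan ring closes by 1,5-insertion, the carbene carbon bonding to the fifth atom of the chain C3–a2–a3–O–CH2. C3 (S) is set by the chiral carboxylate pocket of the catalyst, chosen to match C8, and C2 is expected to form cis to C3 (18) and is then equilibrated by TFA through the ring-opened 4-methoxybenzylic cation to the more stable trans isomer (2S) while C3 stays untouched. Site selectivity is secured by the substrate, since the a3 ether holds the only C–H bonds in a 1,5-relation, the a5 oxygen carries only a methyl group that cannot be reached, and the C7 and C8 hydrogens would require four-membered rings. Keeping the diazo compound dilute and cold holds back azine formation.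

Step 12
Reactants: 19 (2S,3S,8S)-a6-bromo-a5,d3,d5-trimethoxy-2,8-bis(4-methoxyphenyl) inner tetracycle, 20 N,3,5-trimethoxy-N-methylbenzamide
Product: 22 (2S,3S,8S)-a6-(3,5-dimethoxybenzoyl)-a5,d3,d5-trimethoxy-2,8-bis(4-methoxyphenyl) inner tetracycle, via aryllithium 21 (not isolated)
Conditions: n-BuLi, THF, −78 °C; then 20, −78 → 0 °C; H2O
Reagents that add atoms: none
Why: Bromine–lithium exchange at −78 °C outruns deprotonation of any benzylic C–H, and the aryllithium adds once to the amide in a Weinreb ketone synthesis, so the aroyl group should enter at a6 alone.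

Step 13
Reactants: 22 (2S,3S,8S)-a6-(3,5-dimethoxybenzoyl)-a5,d3,d5-trimethoxy-2,8-bis(4-methoxyphenyl) inner tetracycle
Product: 23 (2S,3S,8S)-a6-(3,5-dimethoxybenzoyl)-a5-hydroxy-d3,d5-dimethoxy-2,8-bis(4-methoxyphenyl) inner tetracycle
Conditions: BCl3 (1.2 equiv), CH2Cl2, −78 → −20 °C; H2O
Reagents that add atoms: none
Why: Chelation-controlled demethylation should again cleave only the methoxy group ortho to the new ketone (on a5), and the low temperature and near-stoichiometric BCl3 spare the dihydrobenzofuran, which would in any case reclose to its trans form.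

Step 14
Reactants: 23 (2S,3S,8S)-a6-(3,5-dimethoxybenzoyl)-a5-hydroxy-d3,d5-dimethoxy-2,8-bis(4-methoxyphenyl) inner tetracycle, 14 4-methoxybenzyl chloride
Product: 24 (2S,3S,8S)-a6-(3,5-dimethoxybenzoyl)-a5-[(4-methoxybenzyl)oxy]-d3,d5-dimethoxy-2,8-bis(4-methoxyphenyl) inner tetracycle
Conditions: K2CO3, n-Bu4NI (cat.), DMF, 60 °C
Reagents that add atoms: none
Why: Williamson ether synthesis on the chelated phenol should install the second insertion site under conditions that leave the stereocentres alone.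

Step 15
Reactants: 24 (2S,3S,8S)-a6-(3,5-dimethoxybenzoyl)-a5-[(4-methoxybenzyl)oxy]-d3,d5-dimethoxy-2,8-bis(4-methoxyphenyl) inner tetracycle
Product: 25 hydrazone of 24 at the aroyl carbon (C=N–NH2; geometry at C=N immaterial)
Conditions: N2H4·H2O (excess), AcOH (cat.), n-BuOH, 110 °C
Reagents that add atoms: hydrazine, NN
Why: Acid-catalysed hydrazone condensation with excess hydrazine should convert the only ketone present, and the ethers and the dihydrobenzofuran are inert to it.

Step 16
Reactants: 25 hydrazone of 24 at the aroyl carbon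
Product: 28 (2S,3S,8S,2′R,3′R)-heptamethyl ether of the target (both dihydrobenzofurans trans), via diazo compound 26 (not isolated), via cis isomer 27 (not isolated)
Conditions: MnO2 (10 equiv), CH2Cl2, rt, dark; Rh2(PTAD)4 (1 mol %, enantiomer giving 3′R), 0 °C; filter (Celite); TFA, CH2Cl2, 0 °C → rt
Reagents that add atoms: none
Why: The same donor/donor carbene C–H insertion, now on an open-chain aryl 3,5-dimethoxyphenyl carbene of the well-precedented kind, should close the outer furan by 1,5-insertion into the a5 ether CH2, with C3′ (R) set by the catalyst and C2′ brought to trans (R) by the TFA equilibration.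

Step 17
Reactants: 28 (2S,3S,8S,2′R,3′R)-heptamethyl ether of the target
Product: 29 CNP0136963.1 (2S,3S,8S,2′R,3′R)
Conditions: BBr3 (excess), CH2Cl2, −78 °C → rt; MeOH, then H2O
Reagents that add atoms: none
Why: BBr3 cleavage of all seven aryl methyl ethers is the usual end game for oligostilbenes, and because both dihydrobenzofurans are already the trans isomers any reversible opening at C2 or C2′ should return the same configuration while C3, C3′ and C8 cannot ionise.

**Compound list**

1 | methyl 3,5-dimethoxybenzoate | COC(=O)c1cc(OC)cc(OC)c1 | starting material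
2 | methyl 2-bromo-3,5-dimethoxybenzoate | COC(=O)c1cc(OC)cc(OC)c1Br | intermediate
3 | 1-ethynyl-4-methoxybenzene | COc1ccc(C#C)cc1 | starting material
4 | 2,2′-[(E)-1-(4-methoxyphenyl)ethene-1,2-diyl]bis(4,4,5,5-tetramethyl-1,3,2-dioxaborolane) | COc1ccc(cc1)/C(B1OC(C)(C)C(C)(C)O1)=C/B1OC(C)(C)C(C)(C)O1 | intermediate
5 | 1-iodo-3,5-dimethoxybenzene | COc1cc(I)cc(OC)c1 | starting material
6 | 2-[(E)-2-(3,5-dimethoxyphenyl)-1-(4-methoxyphenyl)ethenyl]-4,4,5,5-tetramethyl-1,3,2-dioxaborolane | COc1ccc(cc1)/C(B1OC(C)(C)C(C)(C)O1)=C/c1cc(OC)cc(OC)c1 | intermediate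
7 | methyl (Z)-2-[2-(3,5-dimethoxyphenyl)-1-(4-methoxyphenyl)ethenyl]-3,5-dimethoxybenzoate (formed in the flask) | COc1ccc(cc1)/C(c1c(OC)cc(OC)cc1C(=O)OC)=C/c1cc(OC)cc(OC)c1 | intermediate
8 | (Z)-2-[2-(3,5-dimethoxyphenyl)-1-(4-methoxyphenyl)ethenyl]-3,5-dimethoxybenzoic acid | COc1ccc(cc1)/C(c1c(OC)cc(OC)cc1C(=O)O)=C/c1cc(OC)cc(OC)c1 | intermediate
9 | 2-[(1S)-2-(3,5-dimethoxyphenyl)-1-(4-methoxyphenyl)ethyl]-3,5-dimethoxybenzoic acid | COc1ccc(cc1)[C@H](Cc1cc(OC)cc(OC)c1)c1c(OC)cc(OC)cc1C(=O)O | intermediate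
10 | 2-[(1S)-2-(2-bromo-3,5-dimethoxyphenyl)-1-(4-methoxyphenyl)ethyl]-3,5-dimethoxybenzoic acid | COc1ccc(cc1)[C@H](Cc1cc(OC)cc(OC)c1Br)c1c(OC)cc(OC)cc1C(=O)O | intermediate
11 | mixed trifluoroacetic anhydride of 10 (formed in the flask) | COc1ccc(cc1)[C@H](Cc1cc(OC)cc(OC)c1Br)c1c(OC)cc(OC)cc1C(=O)OC(=O)C(F)(F)F | intermediate
12 | (10S)-1-bromo-2,4,7,9-tetramethoxy-10-(4-methoxyphenyl)-10,11-dihydro-5H-dibenzo[a,d][7]annulen-5-one | COc1ccc(cc1)[C@@H]1Cc2c(Br)c(OC)cc(OC)c2C(=O)c2cc(OC)cc(OC)c21 | intermediate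
13 | (10S)-1-bromo-4-hydroxy-2,7,9-trimethoxy-10-(4-methoxyphenyl)-10,11-dihydro-5H-dibenzo[a,d][7]annulen-5-one | COc1ccc(cc1)[C@@H]1Cc2c(Br)c(OC)cc(O)c2C(=O)c2cc(OC)cc(OC)c21 | intermediate
14 | 4-methoxybenzyl chloride | COc1ccc(CCl)cc1 | starting material
15 | (10S)-1-bromo-2,7,9-trimethoxy-4-[(4-methoxybenzyl)oxy]-10-(4-methoxyphenyl)-10,11-dihydro-5H-dibenzo[a,d][7]annulen-5-one | COc1ccc(cc1)[C@@H]1Cc2c(Br)c(OC)cc(OCc3ccc(OC)cc3)c2C(=O)c2cc(OC)cc(OC)c21 | intermediate
16 | hydrazone of 15 at C5 | COc1ccc(cc1)[C@@H]1Cc2c(Br)c(OC)cc(OCc3ccc(OC)cc3)c2C(=NN)c2cc(OC)cc(OC)c21 | intermediate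
17 | (10S)-1-bromo-5-diazo-2,7,9-trimethoxy-4-[(4-methoxybenzyl)oxy]-10-(4-methoxyphenyl)-10,11-dihydro-5H-dibenzo[a,d][7]annulene (formed in the flask) | COc1ccc(cc1)[C@@H]1Cc2c(Br)c(OC)cc(OCc3ccc(OC)cc3)c2C(=[N+]=[N-])c2cc(OC)cc(OC)c21 | intermediate
18 | (2R,3S,8S) cis isomer of 19 (formed in the flask) | COc1ccc([C@@H]2Cc3c4c(cc(OC)c3Br)O[C@@H](c3ccc(OC)cc3)[C@H]4c3cc(OC)cc(OC)c32)cc1 | intermediate
19 | (2S,3S,8S)-a6-bromo-a5,d3,d5-trimethoxy-2,8-bis(4-methoxyphenyl) inner tetracycle (trans-2,3-dihydrobenzofuran on a2/a3 of the dibenzosuberane) | COc1ccc([C@@H]2Cc3c4c(cc(OC)c3Br)O[C@H](c3ccc(OC)cc3)[C@H]4c3cc(OC)cc(OC)c32)cc1 | intermediate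
20 | N,3,5-trimethoxy-N-methylbenzamide | CON(C)C(=O)c1cc(OC)cc(OC)c1 | starting material
21 | a6-lithio analogue of 19 (formed in the flask) | COc1ccc([C@@H]2Cc3c4c(cc(OC)c3[Li])O[C@H](c3ccc(OC)cc3)[C@H]4c3cc(OC)cc(OC)c32)cc1 | intermediate
22 | (2S,3S,8S)-a6-(3,5-dimethoxybenzoyl)-a5,d3,d5-trimethoxy-2,8-bis(4-methoxyphenyl) inner tetracycle | COc1ccc([C@@H]2Cc3c4c(cc(OC)c3C(=O)c3cc(OC)cc(OC)c3)O[C@H](c3ccc(OC)cc3)[C@H]4c3cc(OC)cc(OC)c32)cc1 | intermediate
23 | (2S,3S,8S)-a6-(3,5-dimethoxybenzoyl)-a5-hydroxy-d3,d5-dimethoxy-2,8-bis(4-methoxyphenyl) inner tetracycle | COc1ccc([C@@H]2Cc3c4c(cc(O)c3C(=O)c3cc(OC)cc(OC)c3)O[C@H](c3ccc(OC)cc3)[C@H]4c3cc(OC)cc(OC)c32)cc1 | intermediate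
24 | (2S,3S,8S)-a6-(3,5-dimethoxybenzoyl)-a5-[(4-methoxybenzyl)oxy]-d3,d5-dimethoxy-2,8-bis(4-methoxyphenyl) inner tetracycle | COc1ccc([C@@H]2Cc3c4c(cc(OCc5ccc(OC)cc5)c3C(=O)c3cc(OC)cc(OC)c3)O[C@H](c3ccc(OC)cc3)[C@H]4c3cc(OC)cc(OC)c32)cc1 | intermediate
25 | hydrazone of 24 at the aroyl carbon | COc1ccc([C@@H]2Cc3c4c(cc(OCc5ccc(OC)cc5)c3C(=NN)c3cc(OC)cc(OC)c3)O[C@H](c3ccc(OC)cc3)[C@H]4c3cc(OC)cc(OC)c32)cc1 | intermediate
26 | diazo compound from 25 (formed in the flask) | COc1ccc([C@@H]2Cc3c4c(cc(OCc5ccc(OC)cc5)c3C(=[N+]=[N-])c3cc(OC)cc(OC)c3)O[C@H](c3ccc(OC)cc3)[C@H]4c3cc(OC)cc(OC)c32)cc1 | intermediate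
27 | (2S,3S,8S,2′S,3′R) isomer of 28 with the outer dihydrobenzofuran cis (formed in the flask) | COc1ccc([C@@H]2Cc3c4c(cc5c3[C@@H](c3cc(OC)cc(OC)c3)[C@@H](c3ccc(OC)cc3)O5)O[C@H](c3ccc(OC)cc3)[C@H]4c3cc(OC)cc(OC)c32)cc1 | intermediate
28 | (2S,3S,8S,2′R,3′R)-heptamethyl ether of the target | COc1ccc([C@@H]2Cc3c4c(cc5c3[C@@H](c3cc(OC)cc(OC)c3)[C@H](c3ccc(OC)cc3)O5)O[C@H](c3ccc(OC)cc3)[C@H]4c3cc(OC)cc(OC)c32)cc1 | intermediate
29 | CNP0136963.1 (2S,3S,8S,2′R,3′R) | Oc1ccc([C@@H]2Cc3c4c(cc5c3[C@@H](c3cc(O)cc(O)c3)[C@H](c3ccc(O)cc3)O5)O[C@H](c3ccc(O)cc3)[C@H]4c3cc(O)cc(O)c32)cc1 | target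

**Step count.** Total: 17 steps. Longest linear sequence: 16 steps (compound 3 to 29, steps 2–17); step 1 feeds in at step 4.

**Steps most likely to fail**

Step 11. The catalyst may fail to override the facial bias that C8 imposes on the carbene carbon inside the seven-membered ring, giving the wrong configuration at C3. The hindered diazo compound may also couple with the carbene to an azine faster than it inserts. The fallback sets out from 15 and builds the same ring by carbonyl chemistry known from oligostilbene synthesis. Corey–Chaykovsky methylenation (trimethylsulfonium iodide, n-BuLi, THF) gives the spiro-epoxide F1. Meinwald rearrangement with ZnI2 gives the C3-carbaldehyde F2, whose epimerisable C3 settles under the control of C8 and would need to be checked. Addition of 4-methoxyphenylmagnesium bromide gives the carbinol F3. TFA with pentamethylbenzene then removes the PMB group and ionises the carbinol, and the freed a3 phenol closes the trans ring. The fallback returns to the route at 19.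

Step 5. Hydrogenation may be slow or poorly face-selective because the alkene carbon C8 carries a di-ortho-substituted aryl ring, and every later stereocentre rests on this one. The fallback sets out from 8: hydrogenation over palladium on carbon (H2, EtOAc) gives the racemic acid F4, and preparative chromatography on a chiral stationary phase separates the enantiomers. It returns to the route at 9.

Step 10. Condensation at the tri-ortho-substituted diaryl ketone may stall, with azine formation and slow loss of the PMB group on long heating. The fallback sets out from 15: thionation (P4S10, toluene, 90 °C) gives the thioketone F5, which hydrazine hydrate converts at room temperature far more readily than the ketone. It returns to the route at 16.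

**Further compounds**

F1 | step 11 | (10S)-1-bromo-2,7,9-trimethoxy-4-[(4-methoxybenzyl)oxy]-10-(4-methoxyphenyl)-10,11-dihydrospiro[dibenzo[a,d][7]annulene-5,2′-oxirane] (spiro carbon unassigned) | COc1ccc(cc1)[C@@H]1Cc2c(Br)c(OC)cc(OCc3ccc(OC)cc3)c2C2(CO2)c2cc(OC)cc(OC)c21
F2 | step 11 | (5S,10S)-1-bromo-2,7,9-trimethoxy-4-[(4-methoxybenzyl)oxy]-10-(4-methoxyphenyl)-10,11-dihydro-5H-dibenzo[a,d][7]annulene-5-carbaldehyde | COc1ccc(cc1)[C@@H]1Cc2c(Br)c(OC)cc(OCc3ccc(OC)cc3)c2[C@@H](C=O)c2cc(OC)cc(OC)c21
F3 | step 11 | (4-methoxyphenyl)[(5S,10S)-1-bromo-2,7,9-trimethoxy-4-[(4-methoxybenzyl)oxy]-10-(4-methoxyphenyl)-10,11-dihydro-5H-dibenzo[a,d][7]annulen-5-yl]methanol (carbinol carbon unassigned) | COc1ccc(cc1)[C@@H]1Cc2c(Br)c(OC)cc(OCc3ccc(OC)cc3)c2[C@@H](C(O)c2ccc(OC)cc2)c2cc(OC)cc(OC)c21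
F4 | step 5 | racemic 2-[2-(3,5-dimethoxyphenyl)-1-(4-methoxyphenyl)ethyl]-3,5-dimethoxybenzoic acid | COc1ccc(cc1)C(Cc1cc(OC)cc(OC)c1)c1c(OC)cc(OC)cc1C(=O)O
F5 | step 10 | (10S)-1-bromo-2,7,9-trimethoxy-4-[(4-methoxybenzyl)oxy]-10-(4-methoxyphenyl)-10,11-dihydro-5H-dibenzo[a,d][7]annulene-5-thione | COc1ccc(cc1)[C@@H]1Cc2c(Br)c(OC)cc(OCc3ccc(OC)cc3)c2C(=S)c2cc(OC)cc(OC)c21
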